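## Plan

- **Cuts.** First the C8–O acyl bond (orsellinate) and the side-chain C=C (Wittig). C6=O and the C3 formyl group then go back to carbinols, and the two ring alkenes C4a=C5 and C3=C4 are cut together. The open chain is cut at C8a–C4a (acetylide on an epoxide), at the C3 methylene (glycolate ester methylenation), at C8=C8a (Wittig) and at C6–C7 (aldol).
- **Enabling feature.** The dienyl ether O2–C3=C4–C4a=C5 runs across ring B (C1–O2–C3–C4–C4a–C8a) and ring A (C4a–C5–C6–C7–C8–C8a). It is the 1,3-diene a metathesis cascade leaves when a C5 vinyl group and a C3 enol ether, both hanging from C8a, are relayed through a C4a≡C4 alkyne.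
- **Forward order.** Chain C5–C8, then C8a–C1, then the O2–C3 arm, then C4a–C4. Ring A closes first and ring B follows in the same flask. Oxidation, side chain, ester and deprotection come last.
- **Stereochemistry.** C7 comes from (S)-lactic acid by self-regeneration of the stereocentre. C8 and C8a come from a reagent-controlled epoxidation of the E-allylic alcohol and an invertive opening at C8a, which gives O7/O8 cis and H8/H8a trans. A closed-transition-state allenylmetal addition to a C8 aldehyde would give the C8a epimer instead. C6 is transient.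

Key step: step 14

Conventions: the isochromene numbering of the target is used for all intermediates. TBS = tert-butyldimethylsilyl, TES = triethylsilyl, MOM = methoxymethyl.

Assumption: the aldol of step 2 is drawn as the (6R) carbinol expected from a chair transition state. If the C6 epimer also forms, it can be separated or carried along, because C6 becomes a ketone in step 16.

## Route

Step 1
Reactants: 1 (S)-lactic acid; 2 pivalaldehyde
Product: 3 (2S,5S)-2-tert-butyl-5-methyl-1,3-dioxolan-4-one
Conditions: p-TsOH (cat.), pentane, reflux, Dean–Stark; crystallisation from pentane, −78 °C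
Reagents that add atoms: none
Why: Acid-catalysed acetalisation, the first stage of self-regeneration of stereocentres, should favour the cis acetal, which low-temperature crystallisation frees from the trans isomer, so the lactate configuration is stored in the new acetal centre.

Step 2
Reactants: 3 (2S,5S)-2-tert-butyl-5-methyl-1,3-dioxolan-4-one; 4 acrolein
Product: 6 (2S,5R)-2-tert-butyl-5-[(1R)-1-hydroxyprop-2-en-1-yl]-5-methyl-1,3-dioxolan-4-one, via lithium enolate 5 (not isolated)
Conditions: LiN(iPr)2, THF, −78 °C; then 4, −78 °C; AcOH quench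
Reagents that add atoms: none
Why: In this lithium enolate aldol addition the tert-butyl group shields one face of the planar enolate, so acrolein should bond in the 1,2 sense anti to it with net retention at C7, while the C6 carbinol follows a chair Zimmerman–Traxler arrangement and has no lasting consequence.

Step 3
Reactants: 6 aldol adduct
Product: 7 methyl (2R,3R)-2,3-dihydroxy-2-methylpent-4-enoate
Conditions: HCl (cat.), MeOH, 50 °C
Reagents that add atoms: methanol, CO
Why: Acid-catalysed transesterification with acetal cleavage releases the auxiliary aldehyde without touching C6 or C7 and avoids the retro-aldol path that basic conditions would open.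

Step 4
Reactants: 7 methyl (2R,3R)-2,3-dihydroxy-2-methylpent-4-enoate
Product: 8 methyl (2R,3R)-2,3-bis(TBS-oxy)-2-methylpent-4-enoate
Conditions: TBSOTf (3 equiv), 2,6-lutidine, CH2Cl2, 0 °C to rt
Reagents that add atoms: tert-butyldimethylsilyl triflate, CC(C)(C)[Si](C)(C)OS(=O)(=O)C(F)(F)F
Why: Silylation with a silyl triflate and a hindered pyridine base is the standard way to cap a secondary and a tertiary hydroxyl in one operation, and it gives groups that later leave under non-acidic fluoride conditions.

Step 5
Reactants: 8 bis-silyl ester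
Product: 9 (2R,3R)-2,3-bis(TBS-oxy)-2-methylpent-4-enal
Conditions: iBu2AlH (1.1 equiv), CH2Cl2, −78 °C; aq. potassium sodium tartrate
Reagents that add atoms: none
Why: In this partial ester reduction the aluminium hemiacetal of the hindered α-silyloxy ester should persist at −78 °C and collapse to the aldehyde only on work-up, and C7 carries no hydrogen that could epimerise.

Step 6
Reactants: 9 aldehyde; 10 ethyl (triphenylphosphoranylidene)acetate
Product: 11 ethyl (2E,4S,5R)-4,5-bis(TBS-oxy)-4-methylhepta-2,6-dienoate
Conditions: toluene, 80 °C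
Reagents that add atoms: none
Why: Wittig olefination with a stabilised ylide adds C8a and C1 and should give the E-enoate under the thermodynamic control typical of such ylides.

Step 7
Reactants: 11 E-enoate
Product: 12 (2E,4S,5R)-4,5-bis(TBS-oxy)-4-methylhepta-2,6-dien-1-ol
Conditions: iBu2AlH (2.5 equiv), CH2Cl2, −78 °C; aq. potassium sodium tartrate
Reagents that add atoms: none
Why: The 1,2-reduction of an enoate with iBu2AlH gives the primary E-allylic alcohol without conjugate reduction or loss of alkene geometry.

Step 8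
Reactants: 12 E-allylic alcohol
Product: 13 {(2R,3S)-3-[(2S,3R)-2,3-bis(TBS-oxy)pent-4-en-2-yl]oxiran-2-yl}methanol
Conditions: Ti(OiPr)4, D-(−)-diisopropyl tartrate, tBuOOH, 4 Å molecular sieves, CH2Cl2, −20 °C
Reagents that add atoms: tert-butyl hydroperoxide, CC(C)(C)OO
Why: In the Sharpless asymmetric epoxidation the titanium tartrate complex binds the free primary allylic hydroxyl and, with the D-(−)-tartrate, delivers oxygen to the face that gives the (2R)-oxirane series known for simple E-allylic alcohols, which sets C8 (S) and a C8a–O bond to be inverted later, while the silylated C5 vinyl carbinol cannot bind and stays untouched.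

Step 9
Reactants: 14 glycolic acid
Product: 16 (TBS-oxy)acetic acid, via bis-silyl glycolate 15 (not isolated)
Conditions: TBSCl (2.2 equiv), imidazole, DMF, rt; then K2CO3, MeOH–H2O, rt; acidic work-up
Reagents that add atoms: tert-butyldimethylsilyl chloride, CC(C)(C)[Si](C)(C)Cl
Why: Exhaustive silylation followed by selective solvolysis works because a silyl ester is far more labile to mild aqueous base than a primary silyl ether.

Step 10
Reactants: 13 epoxy alcohol; 16 (TBS-oxy)acetic acid
Product: 17 {(2R,3S)-3-[(2S,3R)-2,3-bis(TBS-oxy)pent-4-en-2-yl]oxiran-2-yl}methyl (TBS-oxy)acetate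
Conditions: DCC, DMAP (cat.), CH2Cl2, 0 °C to rt
Reagents that add atoms: none
Why: Steglich esterification joins an unhindered primary alcohol and an unhindered acid under near-neutral conditions that leave the oxirane and the silyl ethers alone.

Step 11
Reactants: 17 epoxy ester
Product: 18 (2R,3S)-3-[(2S,3R)-2,3-bis(TBS-oxy)pent-4-en-2-yl]-2-({[3-(TBS-oxy)prop-1-en-2-yl]oxy}methyl)oxirane
Conditions: Cp2TiMe2 (3 equiv), toluene, 70 °C, dark; chromatography on Et3N-deactivated silica
Reagents that add atoms: dimethyltitanocene, [CH3-].[CH3-].[CH-]1C=CC=C1.[CH-]1C=CC=C1.[Ti+4]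
Why: Petasis methylenation turns the ester carbonyl into the 1,1-disubstituted enol ether with an aluminium-free, non-Lewis-acidic reagent, and running it before the alkyne arrives avoids titanacyclobutene formation while the oxirane offers no π bond to the titanium carbene.

Step 12
Reactants: 18 epoxy enol ether; 19 lithium acetylide–ethylenediamine complex
Product: 20 (3R,4S,5S,6S)-3,4-bis(TBS-oxy)-4-methyl-6-({[3-(TBS-oxy)prop-1-en-2-yl]oxy}methyl)oct-1-en-7-yn-5-ol
Conditions: LiC≡CH·H2NCH2CH2NH2 (5 equiv), DMSO, rt to 40 °C; H2O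
Reagents that add atoms: none
Why: In this SN2 epoxide opening by lithium acetylide in a dipolar aprotic solvent, attack should occur at C8a because C8 is neopentyl-like next to the fully substituted C7, inversion at C8a places the ethynyl group anti to the untouched C8–O bond and so gives the (8S,8aS) array, and the base-stable enol ether is not affected.

Step 13
Reactants: 20 homopropargylic alcohol
Product: 21 (3R,4R,5S,6S)-3,4-bis(TBS-oxy)-5-(TES-oxy)-4-methyl-6-({[3-(TBS-oxy)prop-1-en-2-yl]oxy}methyl)oct-1-en-7-yne, the acyclic C8a-branched dienyne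
Conditions: TESOTf, 2,6-lutidine (excess), CH2Cl2, −78 to 0 °C
Reagents that add atoms: triethylsilyl triflate, CC[Si](CC)(CC)OS(=O)(=O)C(F)(F)F
Why: Silyl triflate silylation with excess hindered base caps the congested O8–H before it can add to the neighbouring enol ether as a six-membered ketal, and it uses a group that leaves together with the others.

Step 14
Reactants: 21 acyclic dienyne
Product: 22 (6R,7R,8S,8aS)-6,7-bis(TBS-oxy)-3-[(TBS-oxy)methyl]-7-methyl-8-(TES-oxy)-6,7,8,8a-tetrahydro-1H-isochromene
Conditions: second-generation Grubbs catalyst RuCl2(H2IMes)(PCy3)(=CHPh) (10 mol %), toluene (0.003 M), 80 °C, argon sparge; Et3N-deactivated silica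
Reagents that add atoms: none
Why: The benzylidene exchanges with the C5 vinyl group, the only monosubstituted alkene, the C5 alkylidene adds across C4a≡C4, the ruthenacyclobutene opens to a C4 vinylcarbene conjugated with the new C4a=C5 bond, and this carbene undergoes [2+2] cycloaddition and cycloreversion with the enol ether C3=CH2, which forms C3=C4 and releases Ru=CH2 to carry the chain, so ethylene is the only by-product. The closest known reaction type is tandem ring-closing dienyne metathesis to fused bicyclic 1,3-dienes, joined here to the equally known ring-closing metathesis of 1,1-disubstituted enol ethers made by ester methylenation. Ring A closes in the exo mode of enyne ring closure, C5 bonding to the internal alkyne carbon C4a in a six-membered ring, whereas the endo mode would demand a seven-membered ring. Ring B closes as a six-membered ring-closing alkene metathesis in which C4 and C3 become the endocyclic enol ether double bond. No stereocentre is created, and C6, C7, C8 and C8a pass through unchanged because the metal touches none of them. The step needs initiation at C5 and a productive orientation at the enol ether: the electron-rich 1,1-disubstituted enol ether is slow to engage the catalyst on its own, both arms hang from C8a so that C4 can reach only C3 and the inert alkoxycarbene Ru=C(OR)R lies off the ring-closing path, full silylation stops O8–H from adding to the enol ether, and high dilution disfavours cross metathesis.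

Step 15
Reactants: 22 bicyclic dienyl ether
Product: 23 (6R,7R,8S,8aS)-3-(hydroxymethyl)-7-methyl-6,7,8,8a-tetrahydro-1H-isochromene-6,7,8-triol
Conditions: Bu4NF (6 equiv), THF, 0 °C to rt; neutral work-up, used at once
Reagents that add atoms: none
Why: Fluoride-induced desilylation removes all four silyl groups under basic, non-acidic conditions, which the acid-sensitive dienyl ether and its doubly allylic C6 carbinol should tolerate.

Step 16
Reactants: 23 tetraol; 24 tert-butyl (triphenylphosphoranylidene)acetate
Product: 26 tert-butyl (2E)-3-[(7S,8S,8aS)-7,8-dihydroxy-7-methyl-6-oxo-6,7,8,8a-tetrahydro-1H-isochromen-3-yl]prop-2-enoate, via keto aldehyde 25 (not isolated)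
Conditions: MnO2 (activated, excess), 24 (1.5 equiv), CH2Cl2–acetone, rt
Reagents that add atoms: none
Why: In this tandem oxidation–Wittig process MnO2 oxidises only the two allylic carbinols (C6–OH to the dienone and C3–CH2OH to the aldehyde) and spares the C7 and C8 hydroxyls, while the stabilised ylide traps the aldehyde rather than the ketone as the E-acrylate.

Step 17
Reactants: 27 methyl orsellinate (methyl 2,4-dihydroxy-6-methylbenzoate)
Product: 28 methyl 2,4-bis(methoxymethoxy)-6-methylbenzoate
Conditions: NaH, MOMCl, DMF, 0 °C to rt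
Reagents that add atoms: chloromethyl methyl ether, COCCl
Why: Williamson-type O-alkylation of the sodium phenoxides caps both phenols, including the hydrogen-bonded ortho one, as acetals that are stable to base and labile to acid.

Step 18
Reactants: 28 bis-MOM ester
Product: 29 2,4-bis(methoxymethoxy)-6-methylbenzoic acid
Conditions: KOH, MeOH–H2O, reflux; then 1 M HCl to pH 4, 0 °C
Reagents that add atoms: potassium hydroxide, [K+].[OH-]
Why: Saponification of the hindered benzoate needs forcing basic conditions, which the MOM acetals tolerate, and cold, mild acidification keeps them in place.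

Step 19
Reactants: 26 dienone diol; 29 protected orsellinic acid
Product: 30 (7S,8S,8aS)-3-[(1E)-3-tert-butoxy-3-oxoprop-1-en-1-yl]-7-hydroxy-7-methyl-6-oxo-6,7,8,8a-tetrahydro-1H-isochromen-8-yl 2,4-bis(methoxymethoxy)-6-methylbenzoate
Conditions: 29 (2 equiv), DCC, DMAP, CH2Cl2, 0 °C to rt
Reagents that add atoms: none
Why: Steglich esterification should acylate the secondary equatorial C8 hydroxyl in preference to the tertiary C7 hydroxyl, and its mild base load limits enolisation toward C8a.

Step 20
Reactants: 30 fully protected ester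
Product: 31 pinophilin G
Conditions: CF3CO2H–CH2Cl2 (1:4), 0 °C to rt; aqueous work-up
Reagents that add atoms: none
Why: Acidolysis cleaves the tert-butyl ester and both aryl MOM acetals in one operation, while the vinylogous-ester dienone, the α-keto tertiary alcohol and the hindered benzoate have no ready ionisation path.

## Compound list

1 | (S)-lactic acid | C[C@H](O)C(=O)O | starting material
2 | pivalaldehyde | CC(C)(C)C=O | starting material
3 | (2S,5S)-2-tert-butyl-5-methyl-1,3-dioxolan-4-one | C[C@@H]1O[C@H](C(C)(C)C)OC1=O | intermediate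
4 | acrolein | C=CC=O | starting material
5 | lithium (2S)-2-tert-butyl-5-methyl-1,3-dioxol-4-olate (enolate of 3) | CC1=C([O-])O[C@@H](C(C)(C)C)O1.[Li+] | intermediate
6 | (2S,5R)-2-tert-butyl-5-[(1R)-1-hydroxyprop-2-en-1-yl]-5-methyl-1,3-dioxolan-4-one | C[C@]1([C@H](O)C=C)O[C@H](C(C)(C)C)OC1=O | intermediate
7 | methyl (2R,3R)-2,3-dihydroxy-2-methylpent-4-enoate | COC(=O)[C@](C)(O)[C@H](O)C=C | intermediate
8 | methyl (2R,3R)-2,3-bis(TBS-oxy)-2-methylpent-4-enoate | COC(=O)[C@](C)(O[Si](C)(C)C(C)(C)C)[C@H](O[Si](C)(C)C(C)(C)C)C=C | intermediate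
9 | (2R,3R)-2,3-bis(TBS-oxy)-2-methylpent-4-enal | O=C[C@](C)(O[Si](C)(C)C(C)(C)C)[C@H](O[Si](C)(C)C(C)(C)C)C=C | intermediate
10 | ethyl (triphenylphosphoranylidene)acetate | CCOC(=O)C=P(c1ccccc1)(c1ccccc1)c1ccccc1 | starting material
11 | ethyl (2E,4S,5R)-4,5-bis(TBS-oxy)-4-methylhepta-2,6-dienoate | CCOC(=O)/C=C/[C@](C)(O[Si](C)(C)C(C)(C)C)[C@H](O[Si](C)(C)C(C)(C)C)C=C | intermediate
12 | (2E,4S,5R)-4,5-bis(TBS-oxy)-4-methylhepta-2,6-dien-1-ol | OC/C=C/[C@](C)(O[Si](C)(C)C(C)(C)C)[C@H](O[Si](C)(C)C(C)(C)C)C=C | intermediate
13 | {(2R,3S)-3-[(2S,3R)-2,3-bis(TBS-oxy)pent-4-en-2-yl]oxiran-2-yl}methanol | OC[C@H]1O[C@@H]1[C@](C)(O[Si](C)(C)C(C)(C)C)[C@H](O[Si](C)(C)C(C)(C)C)C=C | intermediate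
14 | glycolic acid | OCC(=O)O | starting material
15 | tert-butyldimethylsilyl (TBS-oxy)acetate | CC(C)(C)[Si](C)(C)OCC(=O)O[Si](C)(C)C(C)(C)C | intermediate
16 | (TBS-oxy)acetic acid | CC(C)(C)[Si](C)(C)OCC(=O)O | intermediate
17 | {(2R,3S)-3-[(2S,3R)-2,3-bis(TBS-oxy)pent-4-en-2-yl]oxiran-2-yl}methyl (TBS-oxy)acetate | CC(C)(C)[Si](C)(C)OCC(=O)OC[C@H]1O[C@@H]1[C@](C)(O[Si](C)(C)C(C)(C)C)[C@H](O[Si](C)(C)C(C)(C)C)C=C | intermediate
18 | (2R,3S)-3-[(2S,3R)-2,3-bis(TBS-oxy)pent-4-en-2-yl]-2-({[3-(TBS-oxy)prop-1-en-2-yl]oxy}methyl)oxirane | CC(C)(C)[Si](C)(C)OCC(=C)OC[C@H]1O[C@@H]1[C@](C)(O[Si](C)(C)C(C)(C)C)[C@H](O[Si](C)(C)C(C)(C)C)C=C | intermediate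
19 | lithium acetylide–ethylenediamine complex | [Li+].[C-]#C.NCCN | starting material
20 | (3R,4S,5S,6S)-3,4-bis(TBS-oxy)-4-methyl-6-({[3-(TBS-oxy)prop-1-en-2-yl]oxy}methyl)oct-1-en-7-yn-5-ol | C=C[C@@H](O[Si](C)(C)C(C)(C)C)[C@@](C)(O[Si](C)(C)C(C)(C)C)[C@@H](O)[C@@H](C#C)COC(=C)CO[Si](C)(C)C(C)(C)C | intermediate
21 | (3R,4R,5S,6S)-3,4-bis(TBS-oxy)-5-(TES-oxy)-4-methyl-6-({[3-(TBS-oxy)prop-1-en-2-yl]oxy}methyl)oct-1-en-7-yne | C=C[C@@H](O[Si](C)(C)C(C)(C)C)[C@@](C)(O[Si](C)(C)C(C)(C)C)[C@@H](O[Si](CC)(CC)CC)[C@@H](C#C)COC(=C)CO[Si](C)(C)C(C)(C)C | intermediate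
22 | (6R,7R,8S,8aS)-6,7-bis(TBS-oxy)-3-[(TBS-oxy)methyl]-7-methyl-8-(TES-oxy)-6,7,8,8a-tetrahydro-1H-isochromene | CC(C)(C)[Si](C)(C)O[C@@H]1C=C2C=C(CO[Si](C)(C)C(C)(C)C)OC[C@H]2[C@H](O[Si](CC)(CC)CC)[C@]1(C)O[Si](C)(C)C(C)(C)C | intermediate
23 | (6R,7R,8S,8aS)-3-(hydroxymethyl)-7-methyl-6,7,8,8a-tetrahydro-1H-isochromene-6,7,8-triol | O[C@@H]1C=C2C=C(CO)OC[C@H]2[C@H](O)[C@]1(C)O | intermediate
24 | tert-butyl (triphenylphosphoranylidene)acetate | CC(C)(C)OC(=O)C=P(c1ccccc1)(c1ccccc1)c1ccccc1 | starting material
25 | (7S,8S,8aS)-7,8-dihydroxy-7-methyl-6-oxo-6,7,8,8a-tetrahydro-1H-isochromene-3-carbaldehyde | O[C@H]1[C@@H]2COC(C=O)=CC2=CC(=O)[C@@]1(C)O | intermediate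
26 | tert-butyl (2E)-3-[(7S,8S,8aS)-7,8-dihydroxy-7-methyl-6-oxo-6,7,8,8a-tetrahydro-1H-isochromen-3-yl]prop-2-enoate | O[C@H]1[C@@H]2COC(/C=C/C(=O)OC(C)(C)C)=CC2=CC(=O)[C@@]1(C)O | intermediate
27 | methyl orsellinate | COC(=O)c1c(C)cc(O)cc1O | starting material
28 | methyl 2,4-bis(methoxymethoxy)-6-methylbenzoate | COCOc1cc(C)c(C(=O)OC)c(OCOC)c1 | intermediate
29 | 2,4-bis(methoxymethoxy)-6-methylbenzoic acid | COCOc1cc(C)c(C(=O)O)c(OCOC)c1 | intermediate
30 | bis-MOM, tert-butyl ester derivative of pinophilin G | Cc1cc(OCOC)cc(OCOC)c1C(=O)O[C@H]1[C@@H]2COC(/C=C/C(=O)OC(C)(C)C)=CC2=CC(=O)[C@@]1(C)O | intermediate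
31 | pinophilin G, (7S,8S,8aS) | Cc1cc(O)cc(O)c1C(=O)O[C@H]1[C@@H]2COC(/C=C/C(=O)O)=CC2=CC(=O)[C@@]1(C)O | target

## Step count and risks

Total step count: 20. Longest linear sequence: 17 steps (steps 1–8, 10–16, 19 and 20).

**Step 14.** The relay may stall after ring A, because released ethylene can intercept the C4 vinylcarbene faster than the carbene finds the hindered enol ether. The catalyst may also decay at the temperature the second closure needs.
- The fallback sets out from 21 and separates the two ring closures.
- A plain ring-closing enyne metathesis is run deliberately under an ethylene atmosphere (same ruthenium catalyst, CH2Cl2, 40 °C). It should give the ring A cyclohexene that carries a C4a vinyl group and the intact enol ether arm, ring A triene F1.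
- Ring B is then closed in a separate enol ether ring-closing metathesis with the molybdenum alkylidene Mo(=CHCMe2Ph)(=N-2,6-iPr2C6H3)[OCMe(CF3)2]2 (benzene, 60 °C), a catalyst class long used for such closures.
- This returns to the route at 22.

**Step 12.** Substitution at the doubly branched oxirane may be slow. That gives time for attack by the diamine, for erosion of regioselectivity, or for silyl loss. A 1,2-silyl shift from O7 to O8 would be harmless, since all silyl groups fall together in step 15.
- The fallback sets out from 13 and moves the alkynylation ahead of the enol ether, so that Lewis acid assistance becomes possible.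
- Et2AlC≡CSiMe3 (from Me3SiC≡CLi and Et2AlCl, toluene, 0 °C) opens the free epoxy alcohol at C8a to give the silylalkynyl 1,3-diol F2.
- The primary hydroxyl is acylated selectively with 16 (DCC, DMAP, −20 °C) to give the glycolate ester F3.
- TESOTf and 2,6-lutidine give the C8 TES ether F4.
- Cp2TiMe2 methylenation, with the alkyne C–H masked by silicon, gives the silylalkynyl enol ether F5.
- K2CO3 in MeOH removes the alkynyl silane and returns to the route at 21.

**Step 19.** Acyl transfer from a 2,6-disubstituted benzoic acid to a carbinol flanked by C7 and C8a may be sluggish. N-acylurea formation could then take over, and long contact with DMAP could cause loss of the new acyloxy group by vinylogous elimination through C8a–H.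
- The fallback sets out from 26 and builds the arene on the oxygen instead of transferring it.
- Compound 26 is heated (toluene, 110 °C) with the acylketene precursor 2,2-dimethyl-6-(2,4-dioxopentyl)-4H-1,3-dioxin-4-one F6, which is made by dienolate C-acylation of commercial 2,2,6-trimethyl-4H-1,3-dioxin-4-one.
- The sterically undemanding ketene is trapped at O8 as the 3,5,7-trioxooctanoate F7.
- Mild base-induced aldol cyclisation and dehydration (Et3N, CH2Cl2, then AcOH) aromatise F7 to the free orsellinate tert-butyl ester F8.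
- CF3CO2H in CH2Cl2 then returns to the route at 31.

## Further compounds

F1 | step 14 | ring A triene (C4a-vinyl cyclohexene with pendant enol ether, configuration as in 21) | CC(C)(C)[Si](C)(C)O[C@@H]1C=C(C=C)[C@@H](COC(=C)CO[Si](C)(C)C(C)(C)C)[C@H](O[Si](CC)(CC)CC)[C@]1(C)O[Si](C)(C)C(C)(C)C
F2 | step 12 | silylalkynyl 1,3-diol | C=C[C@@H](O[Si](C)(C)C(C)(C)C)[C@@](C)(O[Si](C)(C)C(C)(C)C)[C@@H](O)[C@@H](C#C[Si](C)(C)C)CO
F3 | step 12 | primary (TBS-oxy)acetate of F2 | C=C[C@@H](O[Si](C)(C)C(C)(C)C)[C@@](C)(O[Si](C)(C)C(C)(C)C)[C@@H](O)[C@@H](C#C[Si](C)(C)C)COC(=O)CO[Si](C)(C)C(C)(C)C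
F4 | step 12 | C8 TES ether of F3 | C=C[C@@H](O[Si](C)(C)C(C)(C)C)[C@@](C)(O[Si](C)(C)C(C)(C)C)[C@@H](O[Si](CC)(CC)CC)[C@@H](C#C[Si](C)(C)C)COC(=O)CO[Si](C)(C)C(C)(C)C
F5 | step 12 | silylalkynyl enol ether | C=C[C@@H](O[Si](C)(C)C(C)(C)C)[C@@](C)(O[Si](C)(C)C(C)(C)C)[C@@H](O[Si](CC)(CC)CC)[C@@H](C#C[Si](C)(C)C)COC(=C)CO[Si](C)(C)C(C)(C)C
F6 | step 19 | 2,2-dimethyl-6-(2,4-dioxopentyl)-4H-1,3-dioxin-4-one | CC(=O)CC(=O)CC1=CC(=O)OC(C)(C)O1
F7 | step 19 | C8 3,5,7-trioxooctanoate of 26 | CC(=O)CC(=O)CC(=O)CC(=O)O[C@H]1[C@@H]2COC(/C=C/C(=O)OC(C)(C)C)=CC2=CC(=O)[C@@]1(C)O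
F8 | step 19 | pinophilin G tert-butyl ester | Cc1cc(O)cc(O)c1C(=O)O[C@H]1[C@@H]2COC(/C=C/C(=O)OC(C)(C)C)=CC2=CC(=O)[C@@]1(C)O
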